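**Numbering.** Ring B (ten-membered): C1 (quaternary, bears the C15 methyl), C2, C3, C4, C5 (bears the C16 methyl)=C6, C7, C8, C9, C10. Ring A continues C11 (=C20H2), C12, C13, C14. Lactone: C7–O–C19(=O)–C17(C18H3)–C8.

**Remark on the chemistry:** but-2-ynoic acid (18), the carboxylation product of propyne, is taken as the commercial source of C5, C6, C7 and C16.

**Remark on the chemistry:** the chiral ligand of step 3 is used as the enantiomer that gives the C10 configuration drawn for 8.

## Analysis of the target

Target 37 is a briarane: a cyclohexane (ring A) trans-fused through C1/C10 to a ten-membered carbocycle (ring B), with a γ-lactone fused on the C7–C8 edge of ring B. It has eight stereocentres (C1, C2, C7, C8, C9, C10, C14, C17) and a Z-trisubstituted C5=C6 alkene. On ring A the C15 methyl and the C9 arm are cis, the C14 acetate is axial on the face opposite the methyl, and the C2 and C14 oxygens are 1,3-syn across quaternary C1. The C8 and C9 oxygens are erythro. On the lactone the C18 methyl, the C8 hydroxyl and C6 are all cis, and C9 stands alone on the other face. Sensitive groups are the three secondary acetates (base), the tertiary β-hydroxy lactone (retro-aldol, dehydration, epimerisable C17), the allylic C7–O bond and the exocyclic C11=C20 alkene. The difficulty lies in the strained ten-membered ring with its Z alkene and in the contiguous array C2–C1–C10–C9–C8–C7 with two fully substituted carbons (C1, C8). The strategy rests on the C4–C5 bond: C4 is a ring B methylene bonded to the methyl-bearing sp2 carbon C5. Cutting there leaves a primary alkylmetal at C4 (from a C3=C4 vinyl group on C2) and a Z-alkenyl iodide at C5, with every stereocentre already in place.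

## Retrosynthetic reasoning

**37 back to 34.** The exocyclic methylene is taken back to a C11 ketone (35) and this to its ethylene ketal (34); the C8 hydroxyl is carried as a triethylsilyl ether (36). The ketal keeps a second terminal alkene out of the hydroboration, and the silyl ether keeps the β-hydroxy lactone away from base.

**34 back to 32 (C4–C5).** This bond joins an sp3 methylene to an sp2 carbon of an alkene whose geometry can be fixed beforehand in an alkenyl iodide. Cutting here opens ring B to seco iodo-diene 32 and creates no stereocentre, so the ring closure only has to beat oligomerisation. The forward reaction is hydroboration of C3=C4 to alkylborane 33 and palladium-catalysed coupling with the C5–I bond.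

**32 back to 28 (lactone C19–O7, C7–H).** The lactone is opened to a tert-butyl ester and C7 is taken back to a ketone. Forward, a chelation-controlled hydride reduction of 28 uses the C8 hydroxyl and the bulk of the C9 arm to set C7 (29), acid closes the lactone (30), C17 is equilibrated (31) and C8 is silylated (32).

**28 back to 24 and 25 (C8–C17).** The tertiary C8 carbinol is cut to a C8 ketone and a propanoate nucleophile, Reformatsky reagent 26 made from 25. In 1,2-diketone 24 the C9 hydroxyl is free, so its zinc alkoxide can chelate the C8 carbonyl and steer attack anti to C10. The C9 acetate is added afterwards (27 to 28).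

**24 back to 17 and 21 (C8–C9).** The diketone is the oxidation product of α-diazo-β-hydroxy ketone 23, which is the aldol adduct of aldehyde 17 and diazoketone 21. This one cut brings in C5–C8 together with the Z-iodoalkene, and C9 is set by attack anti to quaternary C1.

**21 back to 18.** The Z-iodoalkene comes from anti hydroiodination of but-2-ynoic acid (19), followed by chain extension with one diazo carbon through mixed anhydride 20.

**17 back to 10.** The aldehyde is the oxidised C9 alcohol 16. The two ring A acetates (15) come from syn-diol 14, and the C2 carbinol of 14 is set by oxidation to vinyl ketone 12 and hydroxyl-directed reduction. The aldol that forms C1–C2 cannot be trusted to set C2, so it is reset here.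

**10 back to 3, 4 and 5 (C10–C9, C1–C2).** Both arms of ring A are attached to enone 3 in one operation: conjugate addition of Grignard reagent 6 (from 4, a hydroxymethyl equivalent) at C10, and trapping of enolate 7 by acrolein 5 at C1, anti to the new arm. Reduction of the C14 ketone and unmasking of C9 give triol 10.

**3 back to 1.** The enone is the partially hydrogenated quinone monoketal 2 of phenol 1. The unsubstituted enone of 2 must be saturated first, because a nucleophile would otherwise add there and not at C10.

## Alternatives that were turned down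

**Alternative 1:** Gold-catalysed closure of ring A.
- Disconnection: C10–C11 of ring A.
- Forward key step: Ph3PAuCl/AgBF4 activates a terminal C11≡C20 alkyne and a C9 silyl enol ether attacks through C10 (6-exo-dig), giving ring A, the exocyclic methylene and the C9 aldehyde of A1.
- For it: the C11=C20 alkene is formed directly under mild catalytic conditions. On this point it is stronger than the chosen route, which needs a ketal hydrolysis and a ketone methylenation (steps 21 and 22).
- Against it: the acyclic substrate must already carry quaternary C1 with the C2 and C14 stereocentres, built without a ring to lean on. The C10 configuration depends on enol ether geometry and on a chair-versus-boat preference that nothing in the substrate secures. A1 is monocyclic, so the ten-membered ring, the lactone and C7–C9 are still to be made, with a reactive exocyclic alkene present throughout.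
- Comparison: the chosen strategy spends its key step on ring B, the hardest part, and sets the ring A stereocentres on a preformed ring. In place of direct methylene formation it offers a late, non-basic methylenation.

**Alternative 2:** Transannular epoxide–allylsilane cyclisation.
- Disconnection: C1–C10 across a fourteen-membered carbocycle.
- Forward key step: BF3·OEt2 opens a C14–C1 epoxide at tertiary C1 and a transannular allylsilane attacks through C10, giving C1–C10, ring A (and so ring B), the C14 alcohol and the exocyclic methylene of A2.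
- For it: it gains more per step than the chosen key step (quaternary C1, C10, the C14 oxygen, the methylene and both rings at once), and a fourteen-membered ring closes more easily than a ten-membered one. On both points it is stronger.
- Against it: it needs a fourteen-membered ring with the lactone, the Z alkene, a defined epoxide and a defined allylsilane, and that ring needs a macrocyclisation of its own. The trans C1/C10 relation depends on the conformation of a flexible macrocycle. The cation at C1 is flanked by the oxygenated C2 and faces the C5=C6 alkene across the ring, so pinacol-type shifts and wrong transannular attack compete. The Lewis acid also threatens the tertiary silyl ether.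
- Comparison: the chosen ring closure creates no stereocentre; all of them are set earlier by simple models on a rigid ring. It offers predictability in place of convergence.

**Alternative 3:** Carbon monoxide insertion into a spiro-epoxide.
- Disconnection: C17–C19, with CO as the source of the lactone carbonyl.
- Forward key step: [(salph)Al(THF)2][Co(CO)4] under CO inserts into the C17–O bond of a C8/C17 spiro-epoxide, giving spiro β-lactone A3, which must then be translactonised to the C7 oxygen.
- For it: C17 is set stereospecifically from the epoxide. On this point it is stronger than the chosen route, which equilibrates C17 (step 18). It is also atom-economical and introduces the base-sensitive lactone last.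
- Against it: it makes one C–C bond and no ring of the skeleton, so ring B still has to be closed by other means. Ring-expanding carbonylation works best on less substituted epoxides; a trisubstituted spiro-epoxide on a medium ring can ionise at C8 under the Lewis acid and rearrange. A3 then needs deprotection at C7 and a four-to-five ring acyl shift that competes with decarboxylation.
- Comparison: the chosen key step closes ring B itself. In place of stereospecific control of C17 it offers a thermodynamic correction at a centre that can be epimerised.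

Key step: step 20

## Route

Step 1
Reactants: 1 4-methoxy-2-methylphenol
Product: 2 7-methyl-1,4-dioxaspiro[4.5]deca-6,9-dien-8-one (quinone monoketal: C14 ketone; C1 methyl; C11 ethylene ketal)
Conditions: PhI(OAc)2, HOCH2CH2OH, CH2Cl2, 0 °C to rt
Reagents that add atoms: ethane-1,2-diol (OCCO)
Why: Oxidative dearomatisation of a para-alkoxyphenol with a hypervalent iodine reagent: the phenoxonium ion is trapped para by the glycol and the mixed ketal closes to the dioxolane with loss of methanol, a known route to quinone monoketals.

Step 2
Reactants: 2 7-methyl-1,4-dioxaspiro[4.5]deca-6,9-dien-8-one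
Product: 3 7-methyl-1,4-dioxaspiro[4.5]dec-6-en-8-one (C1=C10 enone kept)
Conditions: H2 (1 atm), RhCl(PPh3)3 (cat.), benzene, rt
Reagents that add atoms: none
Why: Homogeneous hydrogenation with RhCl(PPh3)3 is governed by alkene substitution, so the disubstituted C12=C13 bond is saturated and the methyl-bearing C1=C10 enone survives, as in the known partial reduction of cross-conjugated cyclohexadienones. This removes the unsubstituted enone, where a nucleophile would otherwise add first.

Step 3
Reactants: 3 7-methyl-1,4-dioxaspiro[4.5]dec-6-en-8-one; 4 (chloromethyl)(isopropoxy)dimethylsilane; 5 acrolein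
Product: 8 aldol adduct 7-(1-hydroxyprop-2-enyl)-6-[(isopropoxydimethylsilyl)methyl]-7-methyl-1,4-dioxaspiro[4.5]decan-8-one (C10 arm cis to the C1 methyl; both C2 epimers), via Grignard reagent 6 (not isolated), via magnesium enolate 7 (not isolated)
Conditions: 4, Mg, THF, rt; then 3, Cu(OTf)2 (cat.), chiral imidazolinium chloride (NHC precursor, cat.), Et2O, −30 °C; then 5, −78 °C
Reagents that add atoms: none
Why: Copper-catalysed asymmetric conjugate addition of a Grignard reagent to a 2-methylcycloalkenone with aldol trapping of the magnesium enolate: the NHC–copper catalyst sets C10, and acrolein enters at C1 anti to the new arm, which fixes the quaternary centre and the trans relation of the C9 and C2 arms. The silylmethyl group is a masked hydroxymethyl (C9). The C2 carbinol is not relied on, since the chair transition state of the ring enolate should favour the unwanted epimer; it is reset in steps 6 and 7.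

Step 4
Reactants: 8 aldol adduct
Product: 10 triol 6-(hydroxymethyl)-7-(1-hydroxyprop-2-enyl)-7-methyl-1,4-dioxaspiro[4.5]decan-8-ol (C14 hydroxyl axial and trans to the C1 methyl; both C2 epimers), via silyl diol 9 (not isolated)
Conditions: LiBH(s-Bu)3, THF, −78 °C; then KF, KHCO3, 30% H2O2, MeOH/THF, rt
Reagents that add atoms: hydrogen peroxide (OO)
Why: The bulky borohydride attacks the C14 ketone along the equatorial trajectory of the chair with the C10 arm equatorial and the C1 methyl axial, giving the axial alcohol anti to the methyl, as in reductions of ketones next to a quaternary carbon. The oxidative work-up with fluoride is a Tamao–Fleming oxidation that turns the C–Si bond into the primary C9 alcohol.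

Step 5
Reactants: 10 triol
Product: 11 C9 tert-butyldimethylsilyl ether of the triol (C2 and C14 hydroxyls free; both C2 epimers)
Conditions: t-BuMe2SiCl, imidazole, DMF, 0 °C
Reagents that add atoms: tert-butyldimethylsilyl chloride (CC(C)(C)[Si](C)(C)Cl)
Why: Silylation is selective for the unhindered primary C9 alcohol over the two neopentyl secondary alcohols.

Step 6
Reactants: 11 C9 silyl ether diol
Product: 12 vinyl ketone 1-[8-hydroxy-7-methyl-6-(tert-butyldimethylsilyloxymethyl)-1,4-dioxaspiro[4.5]decan-7-yl]prop-2-en-1-one (C2 ketone; C14 alcohol)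
Conditions: MnO2, CH2Cl2, rt
Reagents that add atoms: none
Why: MnO2 oxidises allylic alcohols and leaves the saturated axial C14 alcohol alone, so both C2 epimers converge on one enone.

Step 7
Reactants: 12 vinyl ketone
Product: 14 syn-1,3-diol (C2 and C14 hydroxyls syn; C9 silyl ether), via boron chelate 13 (not isolated)
Conditions: Et2BOMe, THF/MeOH (4:1), −78 °C; NaBH4; then AcOH, MeOH co-evaporation
Reagents that add atoms: none
Why: Narasaka–Prasad reduction: the C14 alcohol and the C2 ketone are held in a six-membered boron chelate and external hydride adds axially, anti to the axial C10 substituent of the chelate. This gives the 1,3-syn diol, which is the C2 configuration of the target.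

Step 8
Reactants: 14 syn-1,3-diol
Product: 15 C2/C14 diacetate with C9 silyl ether
Conditions: Ac2O, Et3N, DMAP, CH2Cl2, rt to 40 °C
Reagents that add atoms: acetic anhydride (CC(=O)OC(C)=O)
Why: DMAP-catalysed acylation puts the two ring A acetates of the target on the hindered C2 and C14 alcohols in one operation.

Step 9
Reactants: 15 diacetate silyl ether
Product: 16 C2/C14 diacetate with free C9 alcohol
Conditions: HF·pyridine, pyridine, THF, 0 °C to rt
Reagents that add atoms: none
Why: Buffered fluoride cleaves the primary silyl ether without touching the ketal or the acetates.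

Step 10
Reactants: 16 diacetate alcohol
Product: 17 C2/C14 diacetate C9 aldehyde
Conditions: Dess–Martin periodinane, NaHCO3, CH2Cl2, 0 °C to rt
Reagents that add atoms: none
Why: Dess–Martin oxidation under buffered, non-basic conditions gives the aldehyde without epimerising C10, whose equatorial arm is in any case the stable one.

Step 11
Reactants: 18 but-2-ynoic acid
Product: 19 (Z)-3-iodobut-2-enoic acid
Conditions: NaI, AcOH, 110 °C
Reagents that add atoms: sodium iodide ([Na+].[I-])
Why: Hydroiodination of an ynoic acid by anti addition of HI places iodine at C5 cis to the carboxyl carbon (C7), which fixes the Z geometry that the target needs.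

Step 12
Reactants: 19 (Z)-3-iodobut-2-enoic acid
Product: 21 (Z)-1-diazo-4-iodopent-3-en-2-one, via mixed anhydride 20 (not isolated)
Conditions: i-BuOCOCl, N-methylmorpholine, THF, −20 °C; then Me3SiCHN2, MeCN, 0 °C to rt
Reagents that add atoms: (trimethylsilyl)diazomethane (C[Si](C)(C)C=[N+]=[N-])
Why: Acylation of the diazoalkane by the mixed anhydride (Arndt–Eistert-type diazoketone synthesis) avoids HCl and so keeps the Z alkene; the silyl group is lost on work-up. The diazo carbon becomes C8.

Step 13
Reactants: 17 C9 aldehyde; 21 (Z)-1-diazo-4-iodopent-3-en-2-one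
Product: 23 β-hydroxy α-diazo ketone (C9 carbinol; C8 diazo; C7 ketone; Z-iodoalkene), via lithiated diazoketone 22 (not isolated)
Conditions: LiN(SiMe3)2 added to 17 and 21, THF, −78 °C
Reagents that add atoms: none
Why: Aldol-type addition of a lithiated α-diazoketone to an aldehyde forms C8–C9. The Felkin–Anh model (quaternary C1 as the large group) and lithium chelation between the aldehyde and a ketal oxygen both direct attack anti to C1, which gives the C9 configuration of the target.

Step 14
Reactants: 23 β-hydroxy α-diazo ketone
Product: 24 β-hydroxy 1,2-diketone (C9 carbinol; C8 and C7 ketones)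
Conditions: dimethyldioxirane, acetone, −20 °C
Reagents that add atoms: dimethyldioxirane (CC1(C)OO1)
Why: Dimethyldioxirane oxidises the diazo carbon to a carbonyl group under neutral conditions, faster than it attacks the electron-poor alkenes. The free C9 hydroxyl is kept for the next step.

Step 15
Reactants: 24 β-hydroxy 1,2-diketone; 25 tert-butyl 2-bromopropanoate
Product: 27 Reformatsky adduct (C8 tertiary alcohol carrying the tert-butyl propanoate arm; C9 alcohol; C7 ketone; both C17 epimers), via Reformatsky reagent 26 (not isolated)
Conditions: 25, Zn, THF, rt; then 24, THF, −20 to 0 °C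
Reagents that add atoms: none
Why: Reformatsky addition to the more electrophilic, non-conjugated C8 carbonyl: the first equivalent of 26 forms the C9 zinc alkoxide, which chelates the C8 ketone, and the second adds anti to C10 (chelation control), setting C8. The tert-butyl ester does not lactonise onto the C9 oxygen; C17 forms as a mixture and is settled in step 18.

Step 16
Reactants: 27 Reformatsky adduct
Product: 28 C2/C9/C14 triacetate (C8 tertiary alcohol; C7 ketone; both C17 epimers)
Conditions: Ac2O, pyridine, DMAP (cat.), CH2Cl2, 0 °C to rt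
Reagents that add atoms: acetic anhydride (CC(=O)OC(C)=O)
Why: The secondary C9 alcohol is acylated in preference to the tertiary C8 alcohol; this installs the third acetate and blocks lactonisation through the C9 oxygen.

Step 17
Reactants: 28 triacetate keto ester
Product: 30 iodo-lactone with free C8 hydroxyl (both C17 epimers), via hydroxy ester 29 (not isolated)
Conditions: Zn(BH4)2, Et2O, −20 °C; then CF3CO2H, CH2Cl2, 0 °C
Reagents that add atoms: none
Why: Zn(BH4)2 chelates the C8 hydroxyl and the C7 ketone and delivers hydride 1,2 and anti to the bulky C9 arm, giving the C7 configuration of the target. Anhydrous acid then removes the tert-butyl group and the C7 hydroxyl closes the γ-lactone, leaving the dioxolane intact.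

Step 18
Reactants: 30 iodo-lactone (C17 epimers)
Product: 31 iodo-lactone with the C18 methyl cis to the C8 hydroxyl (single C17 epimer)
Conditions: DBU, toluene, rt
Reagents that add atoms: none
Why: Base-mediated epimerisation α to the lactone carbonyl under thermodynamic control: the methyl group should settle trans to the bulky C9 arm and cis to the small hydroxyl, the all-cis arrangement of the target.

Step 19
Reactants: 31 iodo-lactone
Product: 32 seco iodo-diene (8-O-triethylsilyl; C11 ketal; C2/C9/C14 triacetate; C3=C4 vinyl; Z-C5 iodide)
Conditions: Et3SiOTf, 2,6-lutidine, CH2Cl2, −78 to 0 °C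
Reagents that add atoms: triethylsilyl trifluoromethanesulfonate (CC[Si](CC)(CC)OS(=O)(=O)C(F)(F)F)
Why: A silyl triflate with a hindered pyridine base silylates the tertiary alcohol. The ether blocks retro-aldol cleavage and acyl migration under the basic coupling conditions.

Step 20
Reactants: 32 seco iodo-diene
Product: 34 tricyclic C11 ketal (8-O-triethylsilyl; ring B closed), via C4 alkylborane 33 (not isolated)
Conditions: 9-BBN, THF, rt; then added over 12 h to PdCl2(dppf) (20 mol%), AsPh3 (20 mol%), Cs2CO3, H2O, DMF/THF, rt, 2 mM
Reagents that add atoms: none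
Why: Hydroboration followed by B-alkyl Suzuki–Miyaura macrocyclisation, the closest known reaction type being B-alkyl Suzuki ring closure onto alkenyl iodides. 9-BBN adds anti-Markovnikov to the monosubstituted C3=C4 alkene only, and boron at C4 is 1,3 to the C2 acetate, so no β-elimination is possible. Divalent PdCl2(dppf) is reduced in situ to zerovalent palladium, which inserts into the C5–I bond with retention; base-assisted transmetalation transfers the primary C4 alkyl group, and reductive elimination from the eleven-membered palladacycle forms C4–C5. Ring B closes by end-to-end sp3–sp2 union; no stereocentre is created and the Z geometry is carried over unchanged from 32. The step needs chemoselective hydroboration, which is secured because C11 is a ketal and C3=C4 is the only terminal alkene. It needs cyclisation over oligomerisation, which is secured by slow addition at high dilution and by the trans-diequatorial C2 and C9 arms on ring A, which point both chain ends the same way. It needs reductive elimination to outrun β-hydride elimination, which the wide bite angle of dppf and AsPh3 as co-ligand favour; the mild base at room temperature spares the acetates, the lactone and the silyl ether.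

Step 21
Reactants: 34 tricyclic C11 ketal
Product: 35 tricyclic C11 ketone (8-O-triethylsilyl)
Conditions: PPTS, acetone/H2O (10:1), 55 °C
Reagents that add atoms: water (O)
Why: Acid-catalysed ketal hydrolysis under mild buffered acid that spares the acetates, the lactone and the tertiary silyl ether.

Step 22
Reactants: 35 tricyclic C11 ketone
Product: 36 8-O-triethylsilyl ether of the target (C11=C20 methylene)
Conditions: Zn, CH2Br2, TiCl4, THF/CH2Cl2, 0 °C to rt
Reagents that add atoms: dibromomethane (BrCBr)
Why: Takai–Lombardo methylenation: the non-basic titanium–zinc methylene reagent converts hindered, enolisable ketones without epimerising C10 and tolerates esters and lactones.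

Step 23
Reactants: 36 8-O-triethylsilyl ether of the target
Product: 37 target CNP0187723.2
Conditions: HF·pyridine, THF, 0 °C to rt
Reagents that add atoms: none
Why: Fluoride cleaves the tertiary silyl ether under conditions that leave the acetates, the lactone and both alkenes untouched.

## Compound list

1 | 4-methoxy-2-methylphenol | Cc1cc(OC)ccc1O | starting material
2 | 7-methyl-1,4-dioxaspiro[4.5]deca-6,9-dien-8-one | CC1=CC2(OCCO2)C=CC1=O | intermediate
3 | 7-methyl-1,4-dioxaspiro[4.5]dec-6-en-8-one | CC1=CC2(OCCO2)CCC1=O | intermediate
4 | (chloromethyl)(isopropoxy)dimethylsilane | CC(C)O[Si](C)(C)CCl | starting material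
5 | acrolein (prop-2-enal) | C=CC=O | starting material
6 | [(isopropoxydimethylsilyl)methyl]magnesium chloride | CC(C)O[Si](C)(C)C[Mg]Cl | intermediate (not isolated)
7 | chloromagnesium C14–C1 enolate of the conjugate adduct, C10 set | CC1=C(O[Mg]Cl)CCC2(OCCO2)[C@@H]1C[Si](C)(C)OC(C)C | intermediate (not isolated)
8 | aldol adduct: C14 ketone, C10 silylmethyl arm cis to the C1 methyl and trans to the C2 arm, C2 carbinol as both epimers | C=CC(O)[C@@]1(C)C(=O)CCC2(OCCO2)[C@@H]1C[Si](C)(C)OC(C)C | intermediate
9 | silyl diol: C14 axial alcohol trans to the C1 methyl, silane intact, both C2 epimers | C=CC(O)[C@@]1(C)[C@@H](O)CCC2(OCCO2)[C@@H]1C[Si](C)(C)OC(C)C | intermediate (not isolated)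
10 | triol: C9, C2 and C14 hydroxyls, both C2 epimers | C=CC(O)[C@@]1(C)[C@@H](O)CCC2(OCCO2)[C@@H]1CO | intermediate
11 | C9 tert-butyldimethylsilyl ether of 10, both C2 epimers | C=CC(O)[C@@]1(C)[C@@H](O)CCC2(OCCO2)[C@@H]1CO[Si](C)(C)C(C)(C)C | intermediate
12 | vinyl ketone: C2 ketone, C14 alcohol, C9 silyl ether | C=CC(=O)[C@@]1(C)[C@@H](O)CCC2(OCCO2)[C@@H]1CO[Si](C)(C)C(C)(C)C | intermediate
13 | C14 O-diethylboryl derivative of 12 (boron chelate) | C=CC(=O)[C@@]1(C)[C@@H](OB(CC)CC)CCC2(OCCO2)[C@@H]1CO[Si](C)(C)C(C)(C)C | intermediate (not isolated)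
14 | syn-1,3-diol: C2 and C14 hydroxyls syn, C9 silyl ether | C=C[C@@H](O)[C@@]1(C)[C@@H](O)CCC2(OCCO2)[C@@H]1CO[Si](C)(C)C(C)(C)C | intermediate
15 | C2/C14 diacetate, C9 silyl ether | C=C[C@@H](OC(C)=O)[C@@]1(C)[C@@H](OC(C)=O)CCC2(OCCO2)[C@@H]1CO[Si](C)(C)C(C)(C)C | intermediate
16 | C2/C14 diacetate, C9 primary alcohol | C=C[C@@H](OC(C)=O)[C@@]1(C)[C@@H](OC(C)=O)CCC2(OCCO2)[C@@H]1CO | intermediate
17 | C2/C14 diacetate, C9 aldehyde | C=C[C@@H](OC(C)=O)[C@@]1(C)[C@@H](OC(C)=O)CCC2(OCCO2)[C@@H]1C=O | intermediate
18 | but-2-ynoic acid | CC#CC(=O)O | starting material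
19 | (Z)-3-iodobut-2-enoic acid | OC(=O)/C=C(/C)I | intermediate
20 | isobutyl carbonic (Z)-3-iodobut-2-enoic anhydride | CC(C)COC(=O)OC(=O)/C=C(/C)I | intermediate (not isolated)
21 | (Z)-1-diazo-4-iodopent-3-en-2-one | [N-]=[N+]=CC(=O)/C=C(/C)I | intermediate
22 | 1-lithio derivative of 21 | [Li]C(=[N+]=[N-])C(=O)/C=C(/C)I | intermediate (not isolated)
23 | β-hydroxy α-diazo ketone: C9 carbinol, C8 diazo, C7 ketone, Z-iodoalkene | C=C[C@@H](OC(C)=O)[C@@]1(C)[C@@H](OC(C)=O)CCC2(OCCO2)[C@@H]1[C@@H](O)C(=[N+]=[N-])C(=O)/C=C(/C)I | intermediate
24 | β-hydroxy 1,2-diketone: C9 carbinol, C8 and C7 ketones | C=C[C@@H](OC(C)=O)[C@@]1(C)[C@@H](OC(C)=O)CCC2(OCCO2)[C@@H]1[C@@H](O)C(=O)C(=O)/C=C(/C)I | intermediate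
25 | tert-butyl 2-bromopropanoate | CC(Br)C(=O)OC(C)(C)C | starting material
26 | bromo(1-tert-butoxy-1-oxopropan-2-yl)zinc | CC([Zn]Br)C(=O)OC(C)(C)C | intermediate (not isolated)
27 | Reformatsky adduct: C8 tertiary alcohol, C9 alcohol, C7 ketone, tert-butyl ester, both C17 epimers | C=C[C@@H](OC(C)=O)[C@@]1(C)[C@@H](OC(C)=O)CCC2(OCCO2)[C@@H]1[C@@H](O)[C@](O)(C(C)C(=O)OC(C)(C)C)C(=O)/C=C(/C)I | intermediate
28 | C2/C9/C14 triacetate of 27, both C17 epimers | C=C[C@@H](OC(C)=O)[C@@]1(C)[C@@H](OC(C)=O)CCC2(OCCO2)[C@@H]1[C@@H](OC(C)=O)[C@](O)(C(C)C(=O)OC(C)(C)C)C(=O)/C=C(/C)I | intermediate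
29 | hydroxy ester: C7 alcohol, C8 alcohol, tert-butyl ester, both C17 epimers | C=C[C@@H](OC(C)=O)[C@@]1(C)[C@@H](OC(C)=O)CCC2(OCCO2)[C@@H]1[C@@H](OC(C)=O)[C@](O)(C(C)C(=O)OC(C)(C)C)[C@@H](O)/C=C(/C)I | intermediate (not isolated)
30 | iodo-lactone with free C8 hydroxyl, both C17 epimers | C=C[C@@H](OC(C)=O)[C@@]1(C)[C@@H](OC(C)=O)CCC2(OCCO2)[C@@H]1[C@@H](OC(C)=O)[C@@]1(O)[C@H](/C=C(/C)I)OC(=O)C1C | intermediate
31 | iodo-lactone with free C8 hydroxyl, C18 methyl cis to the C8 hydroxyl | C=C[C@@H](OC(C)=O)[C@@]1(C)[C@@H](OC(C)=O)CCC2(OCCO2)[C@@H]1[C@@H](OC(C)=O)[C@@]1(O)[C@H](/C=C(/C)I)OC(=O)[C@@H]1C | intermediate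
32 | seco iodo-diene, 8-O-triethylsilyl, C11 ketal | C=C[C@@H](OC(C)=O)[C@@]1(C)[C@@H](OC(C)=O)CCC2(OCCO2)[C@@H]1[C@@H](OC(C)=O)[C@@]1(O[Si](CC)(CC)CC)[C@H](/C=C(/C)I)OC(=O)[C@@H]1C | intermediate
33 | C4 alkylborane (B-alkyl-9-BBN) of 32 | C1CC2CCCC(C1)B2CC[C@@H](OC(C)=O)[C@@]1(C)[C@@H](OC(C)=O)CCC2(OCCO2)[C@@H]1[C@@H](OC(C)=O)[C@@]1(O[Si](CC)(CC)CC)[C@H](/C=C(/C)I)OC(=O)[C@@H]1C | intermediate (not isolated)
34 | tricyclic C11 ketal, 8-O-triethylsilyl | C12(OCCO1)CC[C@H](OC(C)=O)[C@@]3(C)[C@H]2[C@@H](OC(C)=O)[C@@]1(O[Si](CC)(CC)CC)[C@H](/C=C(/C)CC[C@H]3OC(C)=O)OC(=O)[C@@H]1C | intermediate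
35 | tricyclic C11 ketone, 8-O-triethylsilyl | O=C1CC[C@H](OC(C)=O)[C@@]2(C)[C@H]1[C@@H](OC(C)=O)[C@@]1(O[Si](CC)(CC)CC)[C@H](/C=C(/C)CC[C@H]2OC(C)=O)OC(=O)[C@@H]1C | intermediate
36 | 8-O-triethylsilyl ether of the target | C=C1CC[C@H](OC(C)=O)[C@@]2(C)[C@H]1[C@@H](OC(C)=O)[C@@]1(O[Si](CC)(CC)CC)[C@H](/C=C(/C)CC[C@H]2OC(C)=O)OC(=O)[C@@H]1C | intermediate
37 | CNP0187723.2: 2,9,14-triacetoxy-8-hydroxy briarane 5Z,11(20)-diene 19,7-lactone | C=C1CC[C@H](OC(C)=O)[C@@]2(C)[C@H]1[C@@H](OC(C)=O)[C@@]1(O)[C@H](/C=C(/C)CC[C@H]2OC(C)=O)OC(=O)[C@@H]1C | target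

## Step count and risk

Total: 23 steps. Longest linear sequence: 21 steps (1 to 37 through steps 1–10 and 13–23). Diazoketone 21 is made in two steps (11 and 12) and joins at step 13.

**Step 20 (key step).** Oligomerisation is the most likely failure: a ten-membered ring with a Z alkene is strained, so intermolecular coupling, protodeboronation and β-hydride elimination can outrun closure, and the aqueous base may also cleave acetates. The fallback keeps the C4–C5 bond but uses a base-free organozinc coupling. It sets out from 33 and comes back at 34. Alkylborane 33 is oxidised with NaBO3 to the C4 primary alcohol F1. I2, PPh3 and imidazole give the C4 primary iodide F2. Zn with LiCl inserts into the alkyl C–I bond only, giving the C4 alkylzinc iodide F3. An intramolecular Negishi coupling with Pd(P(t-Bu)3)2 at high dilution then closes ring B to 34.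

**Step 3.** The β-silyl Grignard reagent is bulky, so low enantioselectivity or 1,2-addition is possible, and trapping of the hindered enolate by acrolein may lose out to acrolein polymerisation. The fallback sets out from 3 and comes back at 17; it introduces C9 as an alkene and forms the enolate in a separate step.
- Hayashi–Miyaura addition of (E)-2-phenylethenylboronic acid to 3 with [Rh(acac)(C2H4)2] and BINAP (the enantiomer that gives the C10 configuration of 8) gives the styryl ketone F4.
- Me3SiCl, NaI and Et3N give the more substituted silyl enol ether F5.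
- MeLi, then ZnCl2 and acrolein give the aldol F6.
- LiBH(s-Bu)3 gives the C14 axial alcohol F7, MnO2 gives the vinyl ketone F8, and Et2BOMe/NaBH4 gives the syn-diol F9.
- Acetylation gives the diacetate F10.
- Ozonolysis at −78 °C, stopped when the electron-rich styryl alkene is consumed and worked up with PPh3, gives aldehyde 17.

**Step 15.** The zinc enolate may attack the conjugated C7 carbonyl or displace iodide at C5 by addition–elimination, and diketone 24 may undergo retro-aldol cleavage. The fallback sets out from 17 and comes back at 28; it keeps C7 as an unreactive amide while C8 is built.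
- Aldol addition of lithiated 2-diazo-N-methoxy-N-methylacetamide to 17 gives the diazo amide F11.
- Dimethyldioxirane gives the α-keto amide F12.
- Reformatsky reagent 26 adds to the C8 ketone under the same chelation control to give the tertiary alcohol F13.
- Acetylation of the C9 hydroxyl gives the acetate F14.
- CH3C≡CMgBr at low temperature converts the amide into the ynone F15.
- NaI in AcOH adds HI anti across the ynone to give 28.

**Step 21.** Once the C11 ketone is free, acid may epimerise C10 towards a cis ring fusion or start transannular reactions of the strained ring, and the methylenation of step 22 may then stall on the hindered bicyclic ketone. The fallback sets out from 32 and comes back at 36; it moves both operations before ring closure, where the equatorial C9 arm on a monocyclic ring A is also the stable one.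
- PPTS in wet acetone hydrolyses 32 to the seco ketone F16.
- Takai–Lombardo methylenation gives the seco triene F17.
- 9-BBN reacts with the monosubstituted C3=C4 vinyl group much faster than with the 1,1-disubstituted C11=C20 methylene, giving the alkylborane F18.
- The coupling under the conditions of step 20 closes ring B and gives 36.

## Further compounds

F1 | step 20 | C4 primary alcohol of the seco iodo-lactone | OCC[C@@H](OC(C)=O)[C@@]1(C)[C@@H](OC(C)=O)CCC2(OCCO2)[C@@H]1[C@@H](OC(C)=O)[C@@]1(O[Si](CC)(CC)CC)[C@H](/C=C(/C)I)OC(=O)[C@@H]1C
F2 | step 20 | C4 primary iodide of the seco iodo-lactone | ICC[C@@H](OC(C)=O)[C@@]1(C)[C@@H](OC(C)=O)CCC2(OCCO2)[C@@H]1[C@@H](OC(C)=O)[C@@]1(O[Si](CC)(CC)CC)[C@H](/C=C(/C)I)OC(=O)[C@@H]1C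
F3 | step 20 | C4 alkylzinc iodide of the seco iodo-lactone | I[Zn]CC[C@@H](OC(C)=O)[C@@]1(C)[C@@H](OC(C)=O)CCC2(OCCO2)[C@@H]1[C@@H](OC(C)=O)[C@@]1(O[Si](CC)(CC)CC)[C@H](/C=C(/C)I)OC(=O)[C@@H]1C
F4 | step 3 | 7-methyl-6-[(E)-2-phenylethenyl]-1,4-dioxaspiro[4.5]decan-8-one, C10 set, both C1 epimers | CC1C(=O)CCC2(OCCO2)[C@@H]1/C=C/c1ccccc1
F5 | step 3 | trimethylsilyl enol ether (C14=C1) of F4 | CC1=C(O[Si](C)(C)C)CCC2(OCCO2)[C@@H]1/C=C/c1ccccc1
F6 | step 3 | styryl aldol adduct, both C2 epimers | C=CC(O)[C@@]1(C)C(=O)CCC2(OCCO2)[C@@H]1/C=C/c1ccccc1
F7 | step 3 | styryl diol, C14 axial alcohol, both C2 epimers | C=CC(O)[C@@]1(C)[C@@H](O)CCC2(OCCO2)[C@@H]1/C=C/c1ccccc1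
F8 | step 3 | styryl vinyl ketone, C14 alcohol | C=CC(=O)[C@@]1(C)[C@@H](O)CCC2(OCCO2)[C@@H]1/C=C/c1ccccc1
F9 | step 3 | styryl syn-1,3-diol | C=C[C@@H](O)[C@@]1(C)[C@@H](O)CCC2(OCCO2)[C@@H]1/C=C/c1ccccc1
F10 | step 3 | styryl C2/C14 diacetate | C=C[C@@H](OC(C)=O)[C@@]1(C)[C@@H](OC(C)=O)CCC2(OCCO2)[C@@H]1/C=C/c1ccccc1
F11 | step 15 | β-hydroxy α-diazo N-methoxy-N-methylamide | C=C[C@@H](OC(C)=O)[C@@]1(C)[C@@H](OC(C)=O)CCC2(OCCO2)[C@@H]1[C@@H](O)C(=[N+]=[N-])C(=O)N(C)OC
F12 | step 15 | β-hydroxy α-keto N-methoxy-N-methylamide | C=C[C@@H](OC(C)=O)[C@@]1(C)[C@@H](OC(C)=O)CCC2(OCCO2)[C@@H]1[C@@H](O)C(=O)C(=O)N(C)OC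
F13 | step 15 | C8 tertiary alcohol amide with tert-butyl propanoate arm, both C17 epimers | C=C[C@@H](OC(C)=O)[C@@]1(C)[C@@H](OC(C)=O)CCC2(OCCO2)[C@@H]1[C@@H](O)[C@](O)(C(C)C(=O)OC(C)(C)C)C(=O)N(C)OC
F14 | step 15 | C9 acetate of F13, both C17 epimers | C=C[C@@H](OC(C)=O)[C@@]1(C)[C@@H](OC(C)=O)CCC2(OCCO2)[C@@H]1[C@@H](OC(C)=O)[C@](O)(C(C)C(=O)OC(C)(C)C)C(=O)N(C)OC
F15 | step 15 | C7 prop-1-ynyl ketone (ynone), both C17 epimers | C=C[C@@H](OC(C)=O)[C@@]1(C)[C@@H](OC(C)=O)CCC2(OCCO2)[C@@H]1[C@@H](OC(C)=O)[C@](O)(C(C)C(=O)OC(C)(C)C)C(=O)C#CC
F16 | step 21 | seco iodo-diene with free C11 ketone | C=C[C@@H](OC(C)=O)[C@@]1(C)[C@@H](OC(C)=O)CCC(=O)[C@@H]1[C@@H](OC(C)=O)[C@@]1(O[Si](CC)(CC)CC)[C@H](/C=C(/C)I)OC(=O)[C@@H]1C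
F17 | step 21 | seco iodo-triene with C11=C20 methylene | C=C[C@@H](OC(C)=O)[C@@]1(C)[C@@H](OC(C)=O)CCC(=C)[C@@H]1[C@@H](OC(C)=O)[C@@]1(O[Si](CC)(CC)CC)[C@H](/C=C(/C)I)OC(=O)[C@@H]1C
F18 | step 21 | C4 alkylborane (B-alkyl-9-BBN) of F17 | C1CC2CCCC(C1)B2CC[C@@H](OC(C)=O)[C@@]1(C)[C@@H](OC(C)=O)CCC(=C)[C@@H]1[C@@H](OC(C)=O)[C@@]1(O[Si](CC)(CC)CC)[C@H](/C=C(/C)I)OC(=O)[C@@H]1C
A1 | alternative 1 | ring A aldehyde with C11 exocyclic methylene and C2 vinyl carbinol acetate | C=C1CC[C@H](OC(C)=O)[C@@]([C@H](OC(C)=O)C=C)(C)[C@H]1C=O
A2 | alternative 2 | bicyclic C14 alcohol with rings A and B and the lactone | C=C1CC[C@H](O)[C@@]2(C)[C@H]1[C@@H](O[Si](C)(C)C(C)(C)C)[C@@]1(O[Si](C)(C)C)[C@H](/C=C(/C)CC[C@H]2O[Si](C)(C)C(C)(C)C)OC(=O)[C@@H]1C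
A3 | alternative 3 | spiro β-lactone on C8 of the bicyclic core | C=C1CC[C@H](OC(C)=O)[C@@]2(C)[C@H]1[C@@H](OC(C)=O)[C@@]1(OC(=O)[C@@H]1C)[C@H](/C=C(/C)CC[C@H]2OC(C)=O)O[Si](CC)(CC)CC
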